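Everything rests on cutting ring A (the pyran) at C4–C4a and O2–C3, which leaves a chiral ring B that is finished first. The feature used is that O2 is already bonded to C1 as the enol of an 8a-hydroxymethylene ketone, while the vinylic C4a–H sits where a five-membered metallacycle from O2 ends. In one operation the catalyst from [Cp*RhCl2]2 and AgSbF6 metalates C4a–H, a crotonoyl sulfoxonium ylide brings in C4 and C3 as a carbene, and cyclodehydration closes ring A. The precursor is the (7R)-configured 8a-hydroxymethylene cyclohex-4a-ene-6,8-dione that already bears the silyl-protected aryl ester. C7 is set by enzymatic desymmetrisation of an achiral 1,3-dione.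

Key step: step 12

Assumption: ring atoms of all intermediates carry the isochromene numbers of the target, and enols are drawn as one tautomer. The ketoreductase is picked from a commercial screening panel for the sense of desymmetrisation drawn; the C6 carbinol configuration is immaterial because C6 is reoxidised.

Step 1
Reactants: 1 2,4-dihydroxy-6-methylbenzaldehyde
Product: 2 4-(tert-butyldimethylsilyloxy)-2-hydroxy-6-methylbenzaldehyde
Conditions: TBSCl (1.05 equiv), imidazole, CH2Cl2, 0 °C
Reagents that add atoms: tert-butyldimethylsilyl chloride, CC(C)(C)[Si](C)(C)Cl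
Why: Chemoselective silyl ether formation, because the 2-OH is held in a hydrogen bond to the formyl oxygen and the free, more acidic 4-OH reacts first.

Step 2
Reactants: 2 4-(tert-butyldimethylsilyloxy)-2-hydroxy-6-methylbenzaldehyde
Product: 3 4-(tert-butyldimethylsilyloxy)-2-methoxy-6-methylbenzaldehyde
Conditions: MeOH, PPh3, DIAD, THF, 0 °C to rt
Reagents that add atoms: methanol, CO
Why: Mitsunobu etherification methylates the chelated 2-OH under neutral conditions, so no carbonate base is present that could strip or scramble the base-labile aryl silyl ether.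

Step 3
Reactants: 3 4-(tert-butyldimethylsilyloxy)-2-methoxy-6-methylbenzaldehyde
Product: 4 4-(tert-butyldimethylsilyloxy)-2-methoxy-6-methylbenzoic acid
Conditions: NaClO2, NaH2PO4, 2-methylbut-2-ene (excess), t-BuOH/H2O, rt
Reagents that add atoms: sodium chlorite, [Na+].[O-]Cl=O
Why: Pinnick oxidation at about pH 4 gives the hindered acid without any ester hydrolysis, so the aryl silyl ether survives, and the alkene scavenger traps HOCl before it can chlorinate the electron-rich ring.

Step 4
Reactants: 5 2-methylcyclohexane-1,3-dione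
Product: 6 2-hydroxy-2-methylcyclohexane-1,3-dione (achiral)
Conditions: dimethyldioxirane (acetone solution, 1.1 equiv), acetone, 0 °C
Reagents that add atoms: dimethyldioxirane, CC1(C)OO1
Why: Electrophilic alpha-hydroxylation of a fully enolised 2-alkyl-1,3-dione by a dioxirane, which delivers oxygen to the nucleophilic C2 and needs no aqueous work-up for the water-soluble product.

Step 5
Reactants: 4 4-(tert-butyldimethylsilyloxy)-2-methoxy-6-methylbenzoic acid; 6 2-hydroxy-2-methylcyclohexane-1,3-dione
Product: 8 1-methyl-2,6-dioxocyclohexyl 4-(tert-butyldimethylsilyloxy)-2-methoxy-6-methylbenzoate (achiral), via aroyl trifluoroacetate 7 (not isolated)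
Conditions: 4, (CF3CO)2O (1.2 equiv), toluene, 0 °C; then 6, rt
Reagents that add atoms: none
Why: Esterification of a hindered acid through its mixed trifluoroacetic anhydride, in which the electron-rich 2,6-disubstituted aroyl group ionises to a linear acylium ion that the tertiary hydroxyl can reach, while the carbinol flanked by two carbonyls cannot ionise or eliminate in the acidic medium.

Step 6
Reactants: 8 1-methyl-2,6-dioxocyclohexyl 4-(tert-butyldimethylsilyloxy)-2-methoxy-6-methylbenzoate
Product: 9 (1R,2S)-2-hydroxy-1-methyl-6-oxocyclohexyl 4-(tert-butyldimethylsilyloxy)-2-methoxy-6-methylbenzoate (C7 R, C6 S; hydroxyl anti to the aroyloxy group)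
Conditions: ketoreductase (panel hit), NADP+ (cat.), i-PrOH (10 vol %), DMSO (5 vol %), KH2PO4/K2HPO4 buffer 0.1 M, pH 7.0, 30 °C
Reagents that add atoms: none
Why: Enzymatic desymmetrising reduction of a 2,2-disubstituted cyclohexane-1,3-dione, in which the active site delivers hydride to one face of one of the two enantiotopic carbonyls and thereby sets C6 (S) and makes C7 a stereocentre (R) at once, at neutral pH where the hindered ester should not migrate.

Step 7
Reactants: 9 (1R,2S)-2-hydroxy-1-methyl-6-oxocyclohexyl 4-(tert-butyldimethylsilyloxy)-2-methoxy-6-methylbenzoate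
Product: 10 (1R,6S)-1-methyl-2-oxo-6-(triethylsilyloxy)cyclohexyl 4-(tert-butyldimethylsilyloxy)-2-methoxy-6-methylbenzoate
Conditions: TESOTf, 2,6-lutidine, CH2Cl2, −78 °C
Reagents that add atoms: triethylsilyl trifluoromethanesulfonate, CC[Si](CC)(CC)OS(=O)(=O)C(F)(F)F
Why: Silyl ether formation masks the C6 hydroxyl so that the base of step 8 cannot trigger retro-aldol cleavage of C6–C7 or acyl migration from the C7 oxygen.

Step 8
Reactants: 10 (1R,6S)-1-methyl-2-oxo-6-(triethylsilyloxy)cyclohexyl 4-(tert-butyldimethylsilyloxy)-2-methoxy-6-methylbenzoate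
Product: 12 (1R,3Z,6S)-6-hydroxy-3-(hydroxymethylidene)-1-methyl-2-oxocyclohexyl 4-(tert-butyldimethylsilyloxy)-2-methoxy-6-methylbenzoate, via silyl-protected hydroxymethylene ketone 11 (not isolated)
Conditions: LiHMDS (2.2 equiv), THF, −78 °C; CF3CH2OCHO, −78 °C; then 1 M HCl, THF, 0 °C to rt
Reagents that add atoms: 2,2,2-trifluoroethyl formate, O=COCC(F)(F)F
Why: Claisen-type formylation of the lithium enolate, where the quaternary C7 lets the C8 ketone enolise only towards C8a, the 2,6-disubstituted benzoate resists attack by the enolate, and the acidic work-up cleaves the alkyl triethylsilyl ether much faster than the acid-robust aryl TBS ether.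

Step 9
Reactants: 12 (1R,3Z,6S)-6-hydroxy-3-(hydroxymethylidene)-1-methyl-2-oxocyclohexyl 4-(tert-butyldimethylsilyloxy)-2-methoxy-6-methylbenzoate
Product: 13 (1R,3Z)-3-(hydroxymethylidene)-1-methyl-2,6-dioxocyclohexyl 4-(tert-butyldimethylsilyloxy)-2-methoxy-6-methylbenzoate
Conditions: Dess–Martin periodinane (1.2 equiv), CH2Cl2, 0 °C to rt
Reagents that add atoms: none
Why: Dess–Martin oxidation of the secondary alcohol under neutral, non-nucleophilic conditions; C7 remains a stereocentre because C8a now carries C1 and the two carbonyl flanks are no longer equivalent.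

Step 10
Reactants: 13 (1R,3Z)-3-(hydroxymethylidene)-1-methyl-2,6-dioxocyclohexyl 4-(tert-butyldimethylsilyloxy)-2-methoxy-6-methylbenzoate
Product: 14 (1R,3Z)-3-(hydroxymethylidene)-1-methyl-2,6-dioxocyclohex-4-en-1-yl 4-(tert-butyldimethylsilyloxy)-2-methoxy-6-methylbenzoate
Conditions: DDQ (1.1 equiv), 1,4-dioxane, rt; filtered and used without storage
Reagents that add atoms: none
Why: Quinone dehydrogenation of a 2-hydroxymethylene ketone, in which DDQ takes hydride from C4a (allylic to the enol) and loss of the acidic C5 proton gives the C4a=C5 enone, which cannot aromatise because C7 is quaternary.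

Step 11
Reactants: 15 trimethylsulfoxonium iodide; 16 (E)-but-2-enoyl chloride
Product: 18 (E)-1-[dimethyl(oxo)-λ6-sulfanylidene]pent-3-en-2-one, via dimethylsulfoxonium methylide 17 (not isolated)
Conditions: 15 (3 equiv), KOt-Bu (3 equiv), THF, reflux; then 16 added slowly, 0 °C to rt
Reagents that add atoms: none
Why: C-acylation of the Corey–Chaykovsky ylide by an acid chloride outruns conjugate addition at 0 °C, and a second equivalent of 17 removes the acidic proton to give the stabilised keto ylide, whose enone is too electron-rich to be cyclopropanated.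

Step 12
Reactants: 14 (1R,3Z)-3-(hydroxymethylidene)-1-methyl-2,6-dioxocyclohex-4-en-1-yl 4-(tert-butyldimethylsilyloxy)-2-methoxy-6-methylbenzoate; 18 (E)-1-[dimethyl(oxo)-λ6-sulfanylidene]pent-3-en-2-one
Product: 21 (7R)-7-methyl-6,8-dioxo-3-[(E)-prop-1-enyl]-7H-isochromen-7-yl 4-(tert-butyldimethylsilyloxy)-2-methoxy-6-methylbenzoate, via C4a-alkylated enedione 19 (not isolated), via C3 hemiketal 20 (not isolated)
Conditions: [Cp*RhCl2]2 (5 mol %), AgSbF6 (20 mol %), NaOAc (30 mol %), 4 Å MS, DCE, 60 °C, 18 (1.5 equiv) added slowly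
Reagents that add atoms: none
Why: Proposed new method: once the formyl/enol unit has rotated so that O2 faces C4a, acetate-assisted metalation by the O2-bound cationic Cp*Rh species should give the five-membered rhodacycle Rh–O2–C1=C8a–C4a, after which 18 binds through carbon, expels dimethyl sulfoxide to leave a rhodium carbene, and migratory insertion with protonolysis places the 2-oxopent-3-enyl chain on C4a (19). The closest known reaction type is carboxylate- or nitrogen-directed aryl C–H alkylation with sulfoxonium ylides under trivalent rhodium catalysis followed by cyclocondensation (isocoumarins, isoquinolines), together with carboxylate-directed beta-vinylic C–H activation of acrylic acids; an enol-directed vinylic C–H bond of a cyclohexenedione has not been used in this way. Ring A closes by 6-exo-trig addition of O2 to the C3 ketone (20) and loss of water, which installs C3=C4 without an oxidant because the ylide arrives at the right oxidation level. No stereocentre is created in 21 (C3 of 20 is transient), and the quaternary C7 takes part in no bond change and cannot epimerise. The step needs C4a–H over C5–H, the formyl C1–H and any aryl C–H, and insertion over cyclopropanation or O-alkylation. Only C4a–H lies within a five-membered chelate from O2, O8 (the director for C1–H metalation) is shielded by the fully substituted C7, both ortho positions of the benzoate are blocked, and slow addition keeps free ylide scarce.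

Step 13
Reactants: 21 (7R)-7-methyl-6,8-dioxo-3-[(E)-prop-1-enyl]-7H-isochromen-7-yl 4-(tert-butyldimethylsilyloxy)-2-methoxy-6-methylbenzoate
Product: 22 (7R)-7-methyl-6,8-dioxo-3-[(E)-prop-1-enyl]-7H-isochromen-7-yl 4-hydroxy-2-methoxy-6-methylbenzoate (target)
Conditions: TBAF (1.1 equiv), AcOH (1.2 equiv), THF, 0 °C
Reagents that add atoms: none
Why: Fluoride-induced cleavage of an aryl silyl ether, buffered by acetic acid so that neither phenoxide nor basic fluoride can open the electrophilic pyran or the non-enolisable beta-diketone.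

Compound list
1 | 2,4-dihydroxy-6-methylbenzaldehyde | Cc1cc(O)cc(O)c1C=O | starting material
2 | 4-(tert-butyldimethylsilyloxy)-2-hydroxy-6-methylbenzaldehyde | Cc1cc(O[Si](C)(C)C(C)(C)C)cc(O)c1C=O | intermediate
3 | 4-(tert-butyldimethylsilyloxy)-2-methoxy-6-methylbenzaldehyde | Cc1cc(O[Si](C)(C)C(C)(C)C)cc(OC)c1C=O | intermediate
4 | 4-(tert-butyldimethylsilyloxy)-2-methoxy-6-methylbenzoic acid | Cc1cc(O[Si](C)(C)C(C)(C)C)cc(OC)c1C(=O)O | intermediate
5 | 2-methylcyclohexane-1,3-dione | CC1C(=O)CCCC1=O | starting material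
6 | 2-hydroxy-2-methylcyclohexane-1,3-dione | CC1(O)C(=O)CCCC1=O | intermediate
7 | 4-(tert-butyldimethylsilyloxy)-2-methoxy-6-methylbenzoic trifluoroacetic anhydride (not isolated) | Cc1cc(O[Si](C)(C)C(C)(C)C)cc(OC)c1C(=O)OC(=O)C(F)(F)F | intermediate
8 | 1-methyl-2,6-dioxocyclohexyl 4-(tert-butyldimethylsilyloxy)-2-methoxy-6-methylbenzoate | CC1(OC(=O)c2c(C)cc(O[Si](C)(C)C(C)(C)C)cc2OC)C(=O)CCCC1=O | intermediate
9 | (1R,2S)-2-hydroxy-1-methyl-6-oxocyclohexyl 4-(tert-butyldimethylsilyloxy)-2-methoxy-6-methylbenzoate | C1C[C@H](O)[C@@](C)(OC(=O)c2c(C)cc(O[Si](C)(C)C(C)(C)C)cc2OC)C(=O)C1 | intermediate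
10 | (1R,6S)-1-methyl-2-oxo-6-(triethylsilyloxy)cyclohexyl 4-(tert-butyldimethylsilyloxy)-2-methoxy-6-methylbenzoate | C1C[C@H](O[Si](CC)(CC)CC)[C@@](C)(OC(=O)c2c(C)cc(O[Si](C)(C)C(C)(C)C)cc2OC)C(=O)C1 | intermediate
11 | (1R,3Z,6S)-3-(hydroxymethylidene)-1-methyl-2-oxo-6-(triethylsilyloxy)cyclohexyl 4-(tert-butyldimethylsilyloxy)-2-methoxy-6-methylbenzoate (not isolated) | C1C[C@H](O[Si](CC)(CC)CC)[C@@](C)(OC(=O)c2c(C)cc(O[Si](C)(C)C(C)(C)C)cc2OC)C(=O)/C1=C\O | intermediate
12 | (1R,3Z,6S)-6-hydroxy-3-(hydroxymethylidene)-1-methyl-2-oxocyclohexyl 4-(tert-butyldimethylsilyloxy)-2-methoxy-6-methylbenzoate | C1C[C@H](O)[C@@](C)(OC(=O)c2c(C)cc(O[Si](C)(C)C(C)(C)C)cc2OC)C(=O)/C1=C\O | intermediate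
13 | (1R,3Z)-3-(hydroxymethylidene)-1-methyl-2,6-dioxocyclohexyl 4-(tert-butyldimethylsilyloxy)-2-methoxy-6-methylbenzoate | C1CC(=O)[C@@](C)(OC(=O)c2c(C)cc(O[Si](C)(C)C(C)(C)C)cc2OC)C(=O)/C1=C\O | intermediate
14 | (1R,3Z)-3-(hydroxymethylidene)-1-methyl-2,6-dioxocyclohex-4-en-1-yl 4-(tert-butyldimethylsilyloxy)-2-methoxy-6-methylbenzoate | C1=CC(=O)[C@@](C)(OC(=O)c2c(C)cc(O[Si](C)(C)C(C)(C)C)cc2OC)C(=O)/C1=C\O | intermediate
15 | trimethylsulfoxonium iodide | C[S+](C)(C)=O.[I-] | starting material
16 | (E)-but-2-enoyl chloride | C/C=C/C(Cl)=O | starting material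
17 | dimethylsulfoxonium methylide (not isolated) | C=S(C)(C)=O | intermediate
18 | (E)-1-[dimethyl(oxo)-λ6-sulfanylidene]pent-3-en-2-one | C/C=C/C(=O)C=S(C)(C)=O | intermediate
19 | (1R,3E)-3-(hydroxymethylidene)-1-methyl-2,6-dioxo-4-[(E)-2-oxopent-3-enyl]cyclohex-4-en-1-yl 4-(tert-butyldimethylsilyloxy)-2-methoxy-6-methylbenzoate (not isolated) | C/C=C/C(=O)CC1=CC(=O)[C@@](C)(OC(=O)c2c(C)cc(O[Si](C)(C)C(C)(C)C)cc2OC)C(=O)/C1=C/O | intermediate
20 | (7R)-3-hydroxy-7-methyl-6,8-dioxo-3-[(E)-prop-1-enyl]-3,4-dihydroisochromen-7-yl 4-(tert-butyldimethylsilyloxy)-2-methoxy-6-methylbenzoate, both C3 epimers (not isolated) | C/C=C/C1(O)CC2=CC(=O)[C@@](C)(OC(=O)c3c(C)cc(O[Si](C)(C)C(C)(C)C)cc3OC)C(=O)C2=CO1 | intermediate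
21 | (7R)-7-methyl-6,8-dioxo-3-[(E)-prop-1-enyl]-7H-isochromen-7-yl 4-(tert-butyldimethylsilyloxy)-2-methoxy-6-methylbenzoate | C/C=C/C1=CC2=CC(=O)[C@@](C)(OC(=O)c3c(C)cc(O[Si](C)(C)C(C)(C)C)cc3OC)C(=O)C2=CO1 | intermediate
22 | (7R)-7-methyl-6,8-dioxo-3-[(E)-prop-1-enyl]-7H-isochromen-7-yl 4-hydroxy-2-methoxy-6-methylbenzoate | C/C=C/C1=CC2=CC(=O)[C@@](C)(OC(=O)c3c(C)cc(O)cc3OC)C(=O)C2=CO1 | target

Total step count: 13.
Longest linear sequence: 11 steps (1, 2, 3, 5, 6, 7, 8, 9, 10, 12, 13).

Steps most likely to fail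

**1. Step 12.**
- The rhodium may be parked as the O2/O8 chelate of the beta-keto enolate.
- Metalation may take place at the formyl C1–H under direction of O8.
- The acidic enol may protonate the ylide and then be O-alkylated.
- The precursor may be lost by self-cycloaddition, or by acyloxy shift with aromatisation, before it is metalated.
- Early loss of the silyl group would only anticipate step 13.

The fallback uses known chemistry; it sets out from acid 4 and comes back at 21. Ring A is prepared on an arene and ring B is dearomatised afterwards. Purchased 5-bromo-1,3-dimethoxy-2-methylbenzene is formylated (POCl3, DMF, Vilsmeier–Haack) to 6-bromo-2,4-dimethoxy-3-methylbenzaldehyde F1. This is demethylated (BBr3, CH2Cl2) to 6-bromo-2,4-dihydroxy-3-methylbenzaldehyde F2. Sonogashira coupling with (E)-pent-3-en-1-yne (PdCl2(PPh3)2, CuI, Et3N, DMF) then gives 2,4-dihydroxy-3-methyl-6-[(E)-pent-3-en-1-ynyl]benzaldehyde F3. Enantioselective hydroxylative dearomatisation with O2, [Cu(MeCN)4]PF6 and (−)-sparteine (DIPEA, DMAP, CH2Cl2, −78 °C) should give (2R,4Z)-2-hydroxy-4-(hydroxymethylidene)-2-methyl-5-[(E)-pent-3-en-1-ynyl]cyclohex-5-ene-1,3-dione F4. CuI-catalysed 6-endo-dig cycloisomerisation in buffered MeCN gives (7R)-7-hydroxy-7-methyl-3-[(E)-prop-1-enyl]isochromene-6,8-dione F5. Acylation of the C7 hydroxyl with 4 under the conditions of step 5 gives 21.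

**2. Step 6.** The bulky, lipophilic diketone may be accepted poorly by the enzyme pocket, the enantiotopic carbonyls may be told apart insufficiently, or the aroyl group may migrate to the new hydroxyl.

The fallback sets out from 8 and comes back at 13. It replaces asymmetric reduction by a racemic shortcut with resolution. Direct formylation of achiral 8 (LiHMDS, CF3CH2OCHO, THF, −78 °C) gives 13 together with its mirror image, (1S,3Z)-3-(hydroxymethylidene)-1-methyl-2,6-dioxocyclohexyl 4-(tert-butyldimethylsilyloxy)-2-methoxy-6-methylbenzoate F6. Condensation of the racemate with (S)-1-phenylethylamine (CH2Cl2, rt) gives two diastereomeric enaminones: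
- (1R,3Z)-1-methyl-2,6-dioxo-3-({[(1S)-1-phenylethyl]amino}methylidene)cyclohexyl 4-(tert-butyldimethylsilyloxy)-2-methoxy-6-methylbenzoate F7
- (1S,3Z)-1-methyl-2,6-dioxo-3-({[(1S)-1-phenylethyl]amino}methylidene)cyclohexyl 4-(tert-butyldimethylsilyloxy)-2-methoxy-6-methylbenzoate F8

These are separated by crystallisation or chromatography. Hydrolysis of F7 (1 M HCl, THF) returns 13. Steps 6 to 9 are bypassed at the price of half the material.

**3. Step 5.** Acylation of the hindered, electron-poor tertiary hydroxyl may be sluggish, trifluoroacetylation may compete, or the alpha-ketol may rearrange with ring contraction.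

The fallback sets out from 4 and 5 and comes back at 8. It forms the C7–O bond instead of the acyl–O bond. Acid 4 is converted (DCC, H2O2, CH2Cl2, 0 °C) into bis[4-(tert-butyldimethylsilyloxy)-2-methoxy-6-methylbenzoyl] peroxide F9. The potassium enolate of 5 (K2CO3, DMF, 0 °C to rt) then attacks the O–O bond through C2, a known oxidative C–O coupling of 2-substituted 1,3-dicarbonyl compounds with diacyl peroxides. This gives 8, and step 4 is no longer needed.

Further compounds
F1 | step 12 | 6-bromo-2,4-dimethoxy-3-methylbenzaldehyde | COc1cc(Br)c(C=O)c(OC)c1C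
F2 | step 12 | 6-bromo-2,4-dihydroxy-3-methylbenzaldehyde | Cc1c(O)cc(Br)c(C=O)c1O
F3 | step 12 | 2,4-dihydroxy-3-methyl-6-[(E)-pent-3-en-1-ynyl]benzaldehyde | C/C=C/C#Cc1cc(O)c(C)c(O)c1C=O
F4 | step 12 | (2R,4Z)-2-hydroxy-4-(hydroxymethylidene)-2-methyl-5-[(E)-pent-3-en-1-ynyl]cyclohex-5-ene-1,3-dione | C/C=C/C#CC1=CC(=O)[C@@](C)(O)C(=O)/C1=C\O
F5 | step 12 | (7R)-7-hydroxy-7-methyl-3-[(E)-prop-1-enyl]isochromene-6,8-dione | C/C=C/C1=CC2=CC(=O)[C@@](C)(O)C(=O)C2=CO1
F6 | step 6 | (1S,3Z)-3-(hydroxymethylidene)-1-methyl-2,6-dioxocyclohexyl 4-(tert-butyldimethylsilyloxy)-2-methoxy-6-methylbenzoate | C1CC(=O)[C@](C)(OC(=O)c2c(C)cc(O[Si](C)(C)C(C)(C)C)cc2OC)C(=O)/C1=C\O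
F7 | step 6 | (1R,3Z)-1-methyl-2,6-dioxo-3-({[(1S)-1-phenylethyl]amino}methylidene)cyclohexyl 4-(tert-butyldimethylsilyloxy)-2-methoxy-6-methylbenzoate | C1CC(=O)[C@@](C)(OC(=O)c2c(C)cc(O[Si](C)(C)C(C)(C)C)cc2OC)C(=O)/C1=C\N[C@@H](C)c1ccccc1
F8 | step 6 | (1S,3Z)-1-methyl-2,6-dioxo-3-({[(1S)-1-phenylethyl]amino}methylidene)cyclohexyl 4-(tert-butyldimethylsilyloxy)-2-methoxy-6-methylbenzoate | C1CC(=O)[C@](C)(OC(=O)c2c(C)cc(O[Si](C)(C)C(C)(C)C)cc2OC)C(=O)/C1=C\N[C@@H](C)c1ccccc1
F9 | step 5 | bis[4-(tert-butyldimethylsilyloxy)-2-methoxy-6-methylbenzoyl] peroxide | Cc1cc(O[Si](C)(C)C(C)(C)C)cc(OC)c1C(=O)OOC(=O)c1c(C)cc(O[Si](C)(C)C(C)(C)C)cc1OC
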